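Follow a small part of the charge of starting material through three set-ups and ask where it ends.

all flasks: starting material 0.25 M
- dusk: time 2.5 h; a closed flask charged with all of it at once and left for 2.5 h
- spring: a single well-mixed tank run continuously and read at steady state, 2.5 h in it on average
- summer: a single well-mixed tank run continuously and read at steady state, 25.0 h in it on average

    starting material → product (k1 = 0.016 s⁻¹)
    starting material → intermediate A (k2 = 7.4 × 10⁻⁴ s⁻¹)
    starting material → intermediate B (k3 = 6.8 × 10⁻⁴ s⁻¹)
    intermediate B ⇌ intermediate C (K4 = 2.4, k4 = 8.0 × 10⁻⁵ s⁻¹)
    intermediate A ⇌ intermediate D (K5 = 0.86, k5 = 3.5 × 10⁻⁴ s⁻¹)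
    intermediate D ⇌ intermediate E (K6 = 5.8, k6 = 4.5 × 10⁻⁴ s⁻¹)
    intermediate C ⇌ intermediate D (K7 = 5.1, k7 = 1.7 × 10⁻⁴ s⁻¹)

* the set-up with the highest amount of product at the outlet or at the end, in percent of the starting material put in ("none" if the first two lie within 2 percentage points) (dusk / spring / summer / none)
* amount of product at the outlet or at the end, in percent of the starting material put in, dusk
* amount of product at the outlet or at the end, in percent of the starting material put in, spring
* amount of product at the outlet or at the end, in percent of the starting material put in, summer

Each step out of starting material is first order, and the scheme has no arrow back to it and none from an intermediate to product. So each part of the charge leaves once, by step 1, 2 or 3, and the rate constants share it out. I fold this into one number, the product share: the constant of step 1 divided by the sum of the constants leaving starting material, the selectivity in its usual sense. Concentration cancels from it.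

k = 0.0174 s⁻¹

share = 0.016 s⁻¹ / k = 91.85 %

Starting material has a half-life of 0.663 min, against 2.5 h in dusk, so I read dusk as the share itself.

Is one number enough for the tanks? There, starting material stands at a level and leaves partly unreacted. With n = k times the mean residence time, the tank balance gives:

yield = share × n / (1 + n)

spring: n = 157, yield = 91.3 %

summer: n = 1570, yield = 91.8 %

Spring falls 0.58 percentage points below the share, inside the margin, so I commit to "none".

The forecast reckons the same way, from “All the intermediates branch off irreversibly and never return”, and gives 91.85 %, 91.27 %, 91.79 % and none.

The simulation gives 91.8 %, 91.3 %, 91.8 % and none. In dusk, half of the turnover of step 1 is done by 0.664 min, while intermediate D has a half-life of 0.43 h by the forward rate of step 6 alone. In dusk, between 1.25 h and 2.50 h, product reads 91.8 % and 91.8 %, while intermediate E goes from 1.62 % to 2.84 %. In spring, 0.00158 M of starting material stands in the tank, 0.634 % of the charge, and product reads 91.3 % of the charge. A neighbour flask like dusk, charged at 0.42 M, has the same share, 91.8 %, and reads 91.8 %.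

The numbers of this flask belong to no real substance; the rest is arithmetic.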